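I could not integrate these set-ups by hand, so I looked for a number that needed no time course.

| flask | substrate | capture agent | free catalyst | remark | time |
|---|---|---|---|---|---|
| elm | 17 mM | 0.850 mM | 3.4 mM | a single well-mixed tank run continuously and read at steady state, 3.0 min in it on average |  |
| cedar | 17 mM (fed, over 1.50 min) | 0.850 mM | 3.4 mM | a stirred flask in which substrate is dosed at a steady rate over 1.50 min without added volume, worked up at 3.0 min | 3.0 min |
| maple | 17 mM | 0.850 mM | 3.4 mM | a closed flask charged with all of it at once and left for 3.0 min | 3.0 min |

    catalyst intermediate → free catalyst + target (k1 = 0.0466 s⁻¹)
    catalyst intermediate → spent catalyst B (k2 = 0.00224 s⁻¹)
    substrate + catalyst intermediate → spent catalyst A (k3 = 0.111 L mol⁻¹ s⁻¹)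
    substrate + free catalyst ⇌ catalyst intermediate (K4 = 21.2 L mol⁻¹, k4 = 4.85 L mol⁻¹ s⁻¹)
    catalyst intermediate + capture agent → trapped intermediate (k5 = 2.29 L mol⁻¹ s⁻¹)

1. the set-up with the highest share of target in all that became target or trapped intermediate, at the outlet or at the end ("none" if the first two lie within 2 percentage points) (elm / cedar / maple / none)
2. share of target in all that became target or trapped intermediate, at the outlet or at the end, elm
3. share of target in all that became target or trapped intermediate, at the outlet or at the end, cedar
4. share of target in all that became target or trapped intermediate, at the outlet or at the end, maple

- a species is counted by the substrate in it: one spent catalyst A counts as two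
- the stated concentrations are those of everything mixed, before any reaction; amounts are the same in each set-up
- the feed brings no volume worth counting
- run time (cedar): 3.0 min

Target and trapped intermediate both leave catalyst intermediate, and both rates carry the same [catalyst intermediate], so it cancels from their ratio. What stays I called the leak: the capture rate constant times [capture agent], a pseudo-first-order constant, divided by the rate constant of the target step. In logarithms this is a plain sum, so I took the numbers in turn. The constants leading to spent catalyst A and B appear in no term of it, though they thin the intermediate. Substrate, free catalyst, dosing time and the binding constants appear in none either; they reach the share second-hand, through how far trapping draws [capture agent] down. The target constant, the capture constant and the capture agent charge each shift the logarithm one for one, so these had to be known well.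

The leak at the charge was 0.0418, which lies 1.38 decades below unity and gives a share of one over one plus the leak, 96.0%. Half a decade of error upward would have meant 88.3%. Capture agent is a product nowhere in the scheme, so I took 96.0% as my floor. A flask losing a quarter of its capture agent stands 0.97 percentage points above that floor, less than the margin of 2 points. I expected trapping to stay within such a loss, and on that expectation I committed to none as best.

The forecast gave 96.6% for elm, 96.3% for cedar and 96.4% for maple, each above my floor, with none as best, holding that “substrate dosing changes how much forms rather than the share”.

The simulation gave 96.6%, 96.3% and 96.4% in that order, and none as best. In elm, the leak at the outlet level of capture agent, 0.707 mM, gives 96.6%. Cedar had not come to rest at 3.0 min: it still held 70.7% of the substrate charged, and 3.01% stood as catalyst intermediate. At 30.0 min its share read 97.1%. Through the leak, that reading corresponds to a target-weighted [capture agent] of 0.606 mM, against 0.850 mM charged.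

The constants were set for the occasion, and the outcome is calculated.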